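**Plan**

- Retrosynthesis: the C7 benzoate and the O2/O3 acetates are cut last. The O1–C6 bond of the oxirane and the O–C5 bond of the β-carbinol are then cut together, which turns the C1/C6 oxirane with its 4,5-diol into an α-4,5-oxirane flanked by a β-O6–H and an α-O1–H. C3–O and C6–O go back to a singlet-oxygen adduct, and C1–O/C2–O to the ipso,ortho-cis-diol of benzoic acid.
- Enabling feature: a trisubstituted C1/C6 oxirane beside an α-O4/β-O5 trans-diol is what a 4,5-oxirane leaves behind after two anti 3-exo openings (O6 onto C5, then O1 onto C6). C1, with its oxygen and C7, is the ipso carbon of benzoic acid.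
- Forward order: the carbocycle is the ring of benzoic acid (no C–C ring closure). Acetonide, endoperoxide (C3–O, C6–O), O6/O7 silylene, PMB ethers on O2/O3, α-4,5-oxirane and PMB on O7 follow. The epoxide walk then builds the C1/C6 oxirane; silylation, PMB removal, benzoylation, acetylation and desilylation finish.
- Stereochemistry: C1 and C2 from the dioxygenase; C3 and C6 from cycloaddition anti to the acetonide; C4/C5 from epoxidation anti to both allylic oxygens; the final C5 and C6 from two SN2 inversions.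
- C7 is carried through the alkoxide step as a PMB ether rather than as the benzoate, so that no acyl shift to O1 or O6 can compete; the benzoate is put on afterwards.

Key step: step 12

Remark (notation): C1 is the ring carbon bearing C7 (the CH2O carbon), C2/C3 carry the acetates, C4/C5 the free hydroxyls, C6 is the oxirane CH; α is the ring face of the oxirane oxygen in the target, β the face of C7; On is the oxygen on Cn.

Remark (assumption): the target belongs to the (1S,2R) series of the benzoate cis-diol, the enantiomer formed by the benzoate dioxygenase of Ralstonia eutropha B9; the strain is taken to be at hand and benzoic acid is the commercial starting material.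

**Route**

Step 1
Reactants: 1 benzoic acid
Product: 2 (1S,2R)-1,2-dihydroxycyclohexa-3,5-diene-1-carboxylic acid
Conditions: Ralstonia eutropha B9 (whole cells), fructose, mineral medium, air, pH 7, 30 °C; then pH 3, EtOAc extraction
Reagents that add atoms: dioxygen O=O
Why: Microbial arene cis-dihydroxylation: the benzoate dioxygenase of the dehydrogenase-deficient mutant adds both oxygens across the ipso and ortho carbons from one face, fixing C1 (S) and C2 (R) in one operation.

Step 2
Reactants: 2 (1S,2R)-1,2-dihydroxycyclohexa-3,5-diene-1-carboxylic acid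
Product: 3 1α,2α-O-isopropylidene acetal of 2 (cis-fused acetonide acid)
Conditions: 2,2-dimethoxypropane, TsOH·H2O (cat.), acetone, 0 °C → rt
Reagents that add atoms: 2,2-dimethoxypropane COC(C)(C)OC
Why: Acid-catalysed transacetalisation (acetonide formation) of the cis-vicinal diol, fast enough at room temperature to outrun dehydrative aromatisation; no stereocentre is touched.

Step 3
Reactants: 3 acetonide acid
Product: 4 methyl ester of 3
Conditions: MeI, K2CO3, DMF, rt
Reagents that add atoms: iodomethane CI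
Why: SN2 O-alkylation of the carboxylate (esterification with an alkyl halide) under non-acidic conditions that spare the acetonide and the diene.

Step 4
Reactants: 4 acetonide methyl ester
Product: 5 methyl 3β,6β-epidioxy-1α,2α-(isopropylidenedioxy)cyclohex-4-ene-1β-carboxylate (endoperoxide)
Conditions: O2, tetraphenylporphyrin (cat.), visible light, CH2Cl2, −20 °C
Reagents that add atoms: dioxygen O=O
Why: [4+2] cycloaddition of singlet oxygen to the cyclohexadiene (photooxygenation), which should take the face opposite the acetonide oxygens and its endo methyl group, placing the new C3–O and C6–O bonds on the β face.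

Step 5
Reactants: 5 endoperoxide ester
Product: 6 1β-(hydroxymethyl)-1α,2α-(isopropylidenedioxy)cyclohex-4-ene-3β,6β-diol
Conditions: LiAlH4, THF, −40 → 0 °C; then H2O, aq. NaOH
Reagents that add atoms: none
Why: Hydride reduction in which LiAlH4 cleaves the O–O bond to the cis-3,6-diol and reduces the ester to the primary alcohol; no C–O bond at C3 or C6 is broken, so both configurations are kept.

Step 6
Reactants: 6 acetonide triol
Product: 7 6,7-O-(di-tert-butylsilylene) derivative of 6 (3β-OH free)
Conditions: tBu2Si(OTf)2, 2,6-lutidine, CH2Cl2, −40 → 0 °C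
Reagents that add atoms: di-tert-butylsilyl bis(trifluoromethanesulfonate) CC(C)(C)[Si](OS(=O)(=O)C(F)(F)F)(OS(=O)(=O)C(F)(F)F)C(C)(C)C
Why: Silylene acetal formation: the primary O7 is silylated first and the tethered silyl triflate closes onto the cis-1,3-related O6 to a six-membered ring, leaving the isolated O3–H free (the selectivity known from 4,6-O-silylene protection of pyranosides).

Step 7
Reactants: 7 silylene acetonide
Product: 8 6,7-O-(di-tert-butylsilylene)-1β-(hydroxymethyl)cyclohex-4-ene-1α,2α,3β,6β-tetrol (free 1α,2α,3β-triol)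
Conditions: AcOH–H2O (4:1), 45 °C
Reagents that add atoms: none
Why: Acid-catalysed acetal hydrolysis; the six-membered di-tert-butylsilylene and the allylic hydroxyl should tolerate warm aqueous acetic acid.

Step 8
Reactants: 8 silylene triol
Product: 9 2α,3β-bis-O-(4-methoxybenzyl) ether of 8 (1α-OH free)
Conditions: NaH (2.3 equiv), PMBCl (2.2 equiv), Bu4NI (cat.), DMF, 0 °C
Reagents that add atoms: 4-methoxybenzyl chloride COc1ccc(CCl)cc1
Why: Williamson etherification in which the two secondary alkoxides (O2, O3) are alkylated while the tertiary O1, flanked by three substituted carbons, should stay free.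

Step 9
Reactants: 9 bis-PMB silylene alkene
Product: 10 4α,5α-epoxide of 9
Conditions: mCPBA, NaHCO3, CH2Cl2, 0 °C → rt
Reagents that add atoms: 3-chloroperoxybenzoic acid O=C(OO)c1cccc(Cl)c1
Why: Prilezhaev epoxidation: both allylic oxygens (the O3 ether and the O6 arm of the silylene) shield the β face and the free tertiary O1–H on the α face can hydrogen-bond the peracid, so the oxirane oxygen should enter on the α face, setting C4 and C5.

Step 10
Reactants: 10 silylene epoxide
Product: 11 4α,5α-epoxy-1β-(hydroxymethyl)-2α,3β-bis(4-methoxybenzyloxy)cyclohexane-1α,6β-diol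
Conditions: HF·pyridine, pyridine, THF, 0 °C
Reagents that add atoms: none
Why: Fluoride-mediated Si–O cleavage (desilylation) under buffered, non-basic conditions, so that no alkoxide is formed and the oxirane stays at C4/C5.

Step 11
Reactants: 11 epoxy triol
Product: 12 7-O-(4-methoxybenzyl) ether of 11 (4α,5α-epoxy-1α,6β-diol 2,3,7-tris-PMB ether)
Conditions: Ag2O, PMBBr (1.2 equiv), CH2Cl2, rt, dark
Reagents that add atoms: 4-methoxybenzyl bromide COc1ccc(CBr)cc1
Why: Ag2O-mediated Williamson etherification (Purdie-type alkylation), which runs without free alkoxide and so cannot start the epoxide migration; the primary hydroxyl should react in preference to the neopentylic secondary O6–H and the tertiary O1–H.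

Step 12
Reactants: 12 4α,5α-epoxy-1α,6β-diol tris-PMB ether
Product: 14 1α,6α-epoxy-4α,5β-diol 2,3,7-tris-PMB ether, via 5β,6β-epoxide 13 (not isolated)
Conditions: KOtBu (0.3 equiv), tBuOH–THF (1:1), 0 °C → rt; aq. NH4Cl
Reagents that add atoms: none
Why: Catalytic tert-butoxide equilibrates the alkoxides: the β-O6 alkoxide attacks C5 opposite the α C5–O bond (3-exo-tet, inversion at C5) to give the β-5,6-oxirane 13 with O4 released on the α face, and the α-O1 alkoxide then attacks C6 opposite the β C6–O bond (3-exo-tet, inversion at C6), closing the α-C1/C6 oxirane and releasing O5 on the β face. The closest known chemistry is the Payne rearrangement and the base-induced epoxide migration of anhydro-cyclitols, here run twice in one flask. The one ring that persists, the C1/C6 oxirane, is closed by intramolecular SN2 displacement in the 3-exo-tet mode. Both new stereocentres are substrate-controlled: C5 takes the configuration dictated by β-O6 and C6 that dictated by α-O1, while C4 keeps its oxygen untouched. The step needs a single migration path and a thermodynamic drive: O3, the one oxygen that could open the oxirane at C4, is an ether, as are O2 and O7, so C4→C5→C6→C1 is the only anti-periplanar route, and the reversible steps should settle on 14, the only trisubstituted oxirane and the only isomer that has traded the tertiary hydroxyl for a secondary one. No ester is present, so acyl shifts cannot compete.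

Step 13
Reactants: 14 1α,6α-epoxy-4α,5β-diol tris-PMB ether
Product: 15 4α,5β-bis-O-triethylsilyl ether of 14
Conditions: TESOTf, 2,6-lutidine, CH2Cl2, −78 °C
Reagents that add atoms: triethylsilyl trifluoromethanesulfonate CC[Si](CC)(CC)OS(=O)(=O)C(F)(F)F
Why: Silyl ether formation with a silyl triflate and a hindered base at low temperature, fast on both secondary hydroxyls and too mild to open the oxirane.

Step 14
Reactants: 15 bis-TES tris-PMB ether
Product: 16 1α,6α-epoxy-1β-(hydroxymethyl)-4α,5β-bis(triethylsilyloxy)cyclohexane-2α,3β-diol (2,3,7-triol)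
Conditions: DDQ (3.6 equiv), CH2Cl2–pH 7 phosphate buffer (10:1), 0 °C → rt
Reagents that add atoms: none
Why: Oxidative cleavage of the three 4-methoxybenzyl ethers by DDQ (oxidation to the oxocarbenium ion, then hydrolysis), to which silyl ethers and the oxirane are inert in buffered medium.

Step 15
Reactants: 16 2,3,7-triol
Product: 17 7-O-benzoate of 16
Conditions: BzCl (1.05 equiv), 2,4,6-collidine, CH2Cl2, −40 → −10 °C
Reagents that add atoms: benzoyl chloride O=C(Cl)c1ccccc1
Why: Nucleophilic acyl substitution with kinetic selection of the primary hydroxyl over the two flanked secondary ones, using a hindered base at low temperature.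

Step 16
Reactants: 17 7-benzoate 2,3-diol
Product: 18 2α,3β-di-O-acetate of 17
Conditions: Ac2O, pyridine, DMAP (cat.), CH2Cl2, 0 °C → rt
Reagents that add atoms: acetic anhydride CC(=O)OC(C)=O
Why: DMAP-catalysed acylation of the two remaining secondary hydroxyls; the silyl ethers on O4/O5 keep the esters in place.

Step 17
Reactants: 18 diacetate benzoate bis-TES ether
Product: 19 target, [2α,3β-diacetoxy-1α,6α-epoxy-4α,5β-dihydroxycyclohex-1β-yl]methyl benzoate
Conditions: HF·pyridine, pyridine, THF, 0 °C
Reagents that add atoms: none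
Why: Fluoride-mediated cleavage of the triethylsilyl ethers in pyridine-buffered HF, conditions under which the esters should not migrate to the liberated vicinal hydroxyls and the oxirane should not be opened.

**Compound list**

1 | benzoic acid | O=C(O)c1ccccc1 | starting material
2 | (1S,2R)-1,2-dihydroxycyclohexa-3,5-diene-1-carboxylic acid (O1, O2 α; CO2H β) | O[C@@H]1C=CC=C[C@@]1(O)C(O)=O | intermediate
3 | 1α,2α-O-isopropylidene acetal of 2 | CC1(C)O[C@@H]2C=CC=C[C@@]2(O1)C(O)=O | intermediate
4 | methyl ester of 3 | CC1(C)O[C@@H]2C=CC=C[C@@]2(O1)C(=O)OC | intermediate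
5 | methyl 3β,6β-epidioxy-1α,2α-(isopropylidenedioxy)cyclohex-4-ene-1β-carboxylate | CC1(C)O[C@@H]2[C@@H]3C=C[C@@H](OO3)[C@@]2(O1)C(=O)OC | intermediate
6 | 1β-(hydroxymethyl)-1α,2α-(isopropylidenedioxy)cyclohex-4-ene-3β,6β-diol | CC1(C)O[C@@H]2[C@@H](O)C=C[C@@H](O)[C@@]2(O1)CO | intermediate
7 | 6,7-O-(di-tert-butylsilylene) derivative of 6, 3β-OH free | CC1(C)O[C@@H]2[C@@H](O)C=C[C@H]3O[Si](C(C)(C)C)(C(C)(C)C)OC[C@]32O1 | intermediate
8 | 6,7-O-(di-tert-butylsilylene)-1β-(hydroxymethyl)cyclohex-4-ene-1α,2α,3β,6β-tetrol (1α,2α,3β-triol) | O[C@@H]1[C@@H](O)C=C[C@H]2O[Si](C(C)(C)C)(C(C)(C)C)OC[C@]21O | intermediate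
9 | 2α,3β-bis-O-(4-methoxybenzyl) ether of 8, 1α-OH free | COc1ccc(CO[C@@H]2[C@@H](OCc3ccc(OC)cc3)C=C[C@H]3O[Si](C(C)(C)C)(C(C)(C)C)OC[C@]32O)cc1 | intermediate
10 | 4α,5α-epoxide of 9 | COc1ccc(CO[C@@H]2[C@@H](OCc3ccc(OC)cc3)[C@@H]4O[C@@H]4[C@H]3O[Si](C(C)(C)C)(C(C)(C)C)OC[C@]32O)cc1 | intermediate
11 | 4α,5α-epoxy-1β-(hydroxymethyl)-2α,3β-bis(4-methoxybenzyloxy)cyclohexane-1α,6β-diol | COc1ccc(CO[C@@H]2[C@@H](OCc3ccc(OC)cc3)[C@@H]4O[C@@H]4[C@@H](O)[C@@]2(O)CO)cc1 | intermediate
12 | 4α,5α-epoxy-1α,6β-diol 2,3,7-tris-O-(4-methoxybenzyl) ether (cascade precursor) | COc1ccc(CO[C@@H]2[C@@H](OCc3ccc(OC)cc3)[C@@H]4O[C@@H]4[C@@H](O)[C@@]2(O)COCc2ccc(OC)cc2)cc1 | intermediate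
13 | 5β,6β-epoxy-1α,4α-diol 2,3,7-tris-O-(4-methoxybenzyl) ether (not isolated) | COc1ccc(CO[C@@H]2[C@@H](OCc3ccc(OC)cc3)[C@H](O)[C@H]3O[C@H]3[C@@]2(O)COCc2ccc(OC)cc2)cc1 | intermediate
14 | 1α,6α-epoxy-4α,5β-diol 2,3,7-tris-O-(4-methoxybenzyl) ether (cascade product) | COc1ccc(CO[C@@H]2[C@@H](OCc3ccc(OC)cc3)[C@H](O)[C@@H](O)[C@@H]3O[C@]23COCc2ccc(OC)cc2)cc1 | intermediate
15 | 4α,5β-bis-O-triethylsilyl ether of 14 | COc1ccc(CO[C@@H]2[C@@H](OCc3ccc(OC)cc3)[C@H](O[Si](CC)(CC)CC)[C@@H](O[Si](CC)(CC)CC)[C@@H]3O[C@]23COCc2ccc(OC)cc2)cc1 | intermediate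
16 | 1α,6α-epoxy-1β-(hydroxymethyl)-4α,5β-bis(triethylsilyloxy)cyclohexane-2α,3β-diol | O[C@@H]1[C@@H](O)[C@H](O[Si](CC)(CC)CC)[C@@H](O[Si](CC)(CC)CC)[C@@H]2O[C@]12CO | intermediate
17 | 7-O-benzoate of 16 | O[C@@H]1[C@@H](O)[C@H](O[Si](CC)(CC)CC)[C@@H](O[Si](CC)(CC)CC)[C@@H]2O[C@]12COC(=O)c1ccccc1 | intermediate
18 | 2α,3β-di-O-acetate of 17 | CC(=O)O[C@@H]1[C@@H](OC(C)=O)[C@H](O[Si](CC)(CC)CC)[C@@H](O[Si](CC)(CC)CC)[C@@H]2O[C@]12COC(=O)c1ccccc1 | intermediate
19 | [2α,3β-diacetoxy-1α,6α-epoxy-4α,5β-dihydroxycyclohex-1β-yl]methyl benzoate (CNP0171674.1) | CC(=O)O[C@H]1[C@H](O)[C@@H](O)[C@@H]2O[C@]2(COC(=O)c2ccccc2)[C@@H]1OC(C)=O | target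

**Count and risks**

Total steps: 17. Longest linear sequence: 17 (the route is linear from benzoic acid).

Steps most likely to fail:

1. Step 12. The migrations may come to rest as a mixture of the three oxirane isomers, or an alkoxide may open the oxirane of a second molecule. The fallback replaces the first, reversible migration by an irreversible displacement and sets out from 9. OsO4 (cat.) with NMO in acetone–H2O should dihydroxylate the alkene on the α face, anti to both allylic oxygens, to the 4α,5α-diol F1. SO2Cl2/Et3N at −78 °C closes the 4,5-cyclic sulfate F2. HF·pyridine frees O6 and O7 to give the cyclic sulfate 6,7-diol F3, and Ag2O/PMBBr gives the 7-O-PMB cyclic sulfate F4. KOtBu (1.2 equiv) in THF lets O6 open the sulfate at C5 to the 5β,6β-epoxide 4-sulfate F5, whose sulfate monoester cannot return. O1 then closes the C1/C6 oxirane to the 4-O-sulfate of the product F6. Catalytic H2SO4 in THF with one equivalent of water hydrolyses the sulfate ester, and the route is rejoined at 14.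

2. Step 11. Etherification of the neopentylic primary hydroxyl may be slow and lose site selectivity toward O6, or silver-assisted opening of the oxirane may intervene. The fallback sets out from 11 and installs the ester of the target at once. BzCl with 2,4,6-collidine at −40 °C should give the C7 benzoate F7. Catalytic KOtBu in tBuOH–THF at 0 °C, kept short to limit acyl transfer, should effect the same two migrations through the 5β,6β-epoxide benzoate F8 to the benzoate 4,5-diol F9. TESOTf/2,6-lutidine gives the bis-silyl ether F10, and DDQ removes the two PMB ethers to return to the route at 17.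

3. Step 8. The tertiary O1 may be alkylated as well, or base may shift the silylene from O6 to O1 and expose O6 to alkylation. The fallback introduces the two ethers one at a time and sets out from 7. NaH/PMBCl etherifies the only free hydroxyl to the 3-O-PMB acetonide F11. Aqueous AcOH removes the acetonide to the 1α,2α-diol F12. Bu2SnO in refluxing toluene forms the stannylene acetal F13, and PMBCl/CsF in DMF should alkylate its secondary oxygen only, returning to 9.

Further compounds
F1 | step 12 | 4α,5α-diol from 9 (6,7-O-silylene, 2,3-bis-PMB, 1α-OH) | COc1ccc(CO[C@@H]2[C@@H](OCc3ccc(OC)cc3)[C@H](O)[C@H](O)[C@H]3O[Si](C(C)(C)C)(C(C)(C)C)OC[C@]32O)cc1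
F2 | step 12 | 4α,5α-cyclic sulfate of F1 | COc1ccc(CO[C@@H]2[C@@H](OCc3ccc(OC)cc3)[C@@H]4OS(=O)(=O)O[C@@H]4[C@H]3O[Si](C(C)(C)C)(C(C)(C)C)OC[C@]32O)cc1
F3 | step 12 | 4α,5α-cyclic sulfate 1α,6β,7-triol 2,3-bis-PMB ether | COc1ccc(CO[C@@H]2[C@@H](OCc3ccc(OC)cc3)[C@@H]4OS(=O)(=O)O[C@@H]4[C@@H](O)[C@@]2(O)CO)cc1
F4 | step 12 | 7-O-PMB ether of F3 | COc1ccc(CO[C@@H]2[C@@H](OCc3ccc(OC)cc3)[C@@H]4OS(=O)(=O)O[C@@H]4[C@@H](O)[C@@]2(O)COCc2ccc(OC)cc2)cc1
F5 | step 12 | 5β,6β-epoxy-1α-ol 4α-O-sulfate tris-PMB ether, potassium salt (not isolated) | COc1ccc(CO[C@@H]2[C@@H](OCc3ccc(OC)cc3)[C@H](OS(=O)(=O)[O-])[C@H]3O[C@H]3[C@@]2(O)COCc2ccc(OC)cc2)cc1.[K+]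
F6 | step 12 | 4α-O-sulfate of 14, potassium salt | COc1ccc(CO[C@@H]2[C@@H](OCc3ccc(OC)cc3)[C@H](OS(=O)(=O)[O-])[C@@H](O)[C@@H]3O[C@]23COCc2ccc(OC)cc2)cc1.[K+]
F7 | step 11 | 4α,5α-epoxy-1α,6β-diol 2,3-bis-PMB ether 7-benzoate | COc1ccc(CO[C@@H]2[C@@H](OCc3ccc(OC)cc3)[C@@H]4O[C@@H]4[C@@H](O)[C@@]2(O)COC(=O)c2ccccc2)cc1
F8 | step 11 | 5β,6β-epoxy-1α,4α-diol 2,3-bis-PMB ether 7-benzoate (not isolated) | COc1ccc(CO[C@@H]2[C@@H](OCc3ccc(OC)cc3)[C@H](O)[C@H]3O[C@H]3[C@@]2(O)COC(=O)c2ccccc2)cc1
F9 | step 11 | 1α,6α-epoxy-4α,5β-diol 2,3-bis-PMB ether 7-benzoate | COc1ccc(CO[C@@H]2[C@@H](OCc3ccc(OC)cc3)[C@H](O)[C@@H](O)[C@@H]3O[C@]23COC(=O)c2ccccc2)cc1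
F10 | step 11 | 4α,5β-bis-O-triethylsilyl ether of F9 | COc1ccc(CO[C@@H]2[C@@H](OCc3ccc(OC)cc3)[C@H](O[Si](CC)(CC)CC)[C@@H](O[Si](CC)(CC)CC)[C@@H]3O[C@]23COC(=O)c2ccccc2)cc1
F11 | step 8 | 3β-O-PMB ether of 7 | CC1(C)O[C@@H]2[C@@H](OCc3ccc(OC)cc3)C=C[C@H]3O[Si](C(C)(C)C)(C(C)(C)C)OC[C@]32O1
F12 | step 8 | 3β-O-PMB 6,7-O-silylene 1α,2α-diol | O[C@@H]1[C@@H](OCc2ccc(OC)cc2)C=C[C@H]2O[Si](C(C)(C)C)(C(C)(C)C)OC[C@]21O
F13 | step 8 | 1,2-O-dibutylstannylene acetal of F12 (not isolated) | CCCC[Sn]1(CCCC)O[C@@H]2[C@@H](OCc3ccc(OC)cc3)C=C[C@H]3O[Si](C(C)(C)C)(C(C)(C)C)OC[C@]32O1
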